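(All runs are simulated for substances that don't exist; scatter was added.)

Target leaves this flask beside solvolysis product, and the number worth carrying to the next flask is how those two share what reacts.

in all of them: starting material 0.25 M
- south: first nucleophile 2.5 equiv; second nucleophile 0.95 equiv; protic impurity 0.025 M; the very flask that is asked about, followed so far
- north-west: first nucleophile 2.5 equiv; second nucleophile 0.95 equiv; protic impurity 0.050 M; run made earlier
- flask: first nucleophile 2.50 equiv; second nucleophile 0.950 equiv; protic impurity 0.0250 M; time 12 min

- south (time / s: target / %, solvolysis product / %, starting material / %): 25.0: 0.3, 1.6, 94.1; 50.0: 0.5, 4.1, 90.1; 80.0: 1.8, 7.5, 85.4; 90.0: 1.2, 9.0, 83.4; 120: 2.0, 11.8, 78.7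
- north-west (time / min: target / %, solvolysis product / %, starting material / %): 1.00: 1.6, 4.2, 89.0; 3.00: 3.5, 16.7, 69.5; 6.00: 5.6, 30.3, 48.8; 8.00: 6.1, 37.0, 37.9; 12.0: 8.3, 47.4, 24.2

(readings scatter by 0.5 percentage points)

- at 12 min, what has stopped the reaction, if anything has (the second nucleophile has run out first / all of the starting material has reacted / the first nucleophile has run out first / it is still moving)
- how much target there is at 12 min, in percent of the starting material charged
- how much solvolysis product there is at 12 min, in percent of the starting material charged

- a reading or a percentage of target counts all its forms, free or not
- the reaction counts as stopped when no species that holds the starting material changes by six tenths of a point or more over the second half of the time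

We build the flask up one process at a time. First the main step: starting material falls first order, at 0.120 /min in the south run and 0.118 /min in the north-west run, although north-west holds twice the protic impurity. So we put the flask at 12 min where north-west stood, with 24.2 % of starting material left. North-west lost 25 percentage points of it over the second half of that time, so by the stopping rule the flask is still moving. Sent wholly to solvolysis product, the reacted part is 75.8 %.

Now target. We assume one short-lived species with two exits, one first order and one through the first nucleophile. The second exit is pseudo-first-order while that reagent stays near its charge of 0.625 M, and the north-west impurity and target together come to 11.3 % of it. Target over solvolysis product, as amounts accumulated, reads 0.185 at 6.00 min in north-west and 0.175 at 12.0 min, and the later pair over the charge gives 0.280 /M: this scattered reading is our estimate of the capture constant, target formed per solvolysis product formed, per molar of first nucleophile charged. Splitting the reacted part by it gives 11.3 % of target and 64.5 % of solvolysis product.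

Last, the rest: north-west leaves 20 points in species nobody read. Taking that off in the same share, we commit to 8.3 % of target and 47.4 % of solvolysis product.

The forecast, apart from us on both numbers, said it is still moving, with 7.3 % of target and 48.3 % of solvolysis product, since “nothing limits early”. The flask gives it is still moving, with 8.49 % of target and 46.1 % of solvolysis product.

    2 starting material → homo dimer (k = 3.15 × 10⁻⁴ /M/s)
    second nucleophile + intermediate → other capture product (k = 0.0897 /M/s)
    first nucleophile + intermediate → target (k = 0.0161 /M/s)
    starting material → intermediate (k = 0.00190 /s)
    first nucleophile + protic impurity → quenched reagent (k = 0.0162 /M/s)
    crystals ⇌ target, rate k6*(cs6 - [target]) while solid is left; crystals form when [target] > cs6 (solubility = 0.160 M, k = 0.195 /s)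
    intermediate → solvolysis product (k = 0.0519 /s)

The ratio in the flask is 0.184, and our estimate of the capture constant gave 0.175. The intermediate in this flask has a half-life of 0.223 min by the step to solvolysis product, shorter than the 1.1 min by the step to target with charges as made, and at 12 min the first nucleophile stands at 93 % of its charge. For the neighbour flask with 6.20 equiv of first nucleophile, our estimate of the capture constant gives a ratio of 0.434. That flask holds 18.2 % of target and 38.9 % of solvolysis product, a ratio of 0.468.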